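The numbers in the tables are simulated with constants of no real substance, noise included.

- ochre: D 0.29 M; X 0.50 equiv; the very flask that is asked about, followed so far
- flask: D 0.29 M; X 0.500 equiv; time 2.5 d

ochre run (percent of the D and X together charged)

| time / h | G / % | Q / % |
|---|---|---|
| 2.50 | 24.0 | 17.9 |
| 6.00 | 39.2 | 30.2 |
| 12.0 | 48.3 | 38.2 |
| 20.0 | 50.4 | 40.1 |

(scatter of a reading: 0.3 percentage points)

- share of G in G plus Q at 4.0 min
- share of G in G plus Q at 2.0 h
- share of G in G plus Q at 2.5 d



1. We start by adding. In the ochre run, which is the asked flask followed so far, G plus Q stands at 69.4 % at 6.00 h and 86.5 % at 12.0 h.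

2. Something looks odd in this flask. Between 2.50 h and 20.0 h, G grows twice over, yet its share of G plus Q, the selectivity, moves from 57.3 % to 55.7 %.

3. So we count turnovers instead of hours. Suppose the total climbs exponentially to a plateau. Since 12.0 h is twice 6.00 h, the ratio of the two totals, less one, is the part of the gap surviving 6.00 h: 24.6 %. That gives 2.97 h as the half-time, the time in which the total covers half of the way left to its plateau.

4. With it, this flask has covered 44.2 % of the way at 2.50 h and 99.1 % at 20.0 h, a factor 2.24. In the readings Q grew by 2.24 and G by 2.10, a little less than Q. So the odd thing clears: the growth of G follows the way covered, and its small lag behind Q is the small fall of the share.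

5. At 4.0 min the count is 0.0225, so the way covered is 1.54 %. At 2.0 h the count is 0.674, so it is 37.3 %. At 2.5 d the count is 20.2. Drawing the share as a straight line against the way covered, we reckon 58.5 %, 57.5 % and 55.7 %.

6. The forecast differs a little: 58 %, 57.4 % and 55.2 %, the last set lower and given a range down to 51.5 %, since “slow equilibration could continue drifting the ratio”.

7. The flask gives 57.8 %, 57.2 % and 56.2 %.

    D ⇌ X, settled at all times (K = 0.0930)
    X ⇌ L (K = 17.0, k = 0.0450 h⁻¹)
    X → Q (k = 1.10 h⁻¹)
    D + G → Z (k = 0.0780 M⁻¹ h⁻¹)
    D → G (k = 0.140 h⁻¹)
    L → J (k = 0.0560 h⁻¹)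

The forecast is right within the margin on all three. At 0.250 d the half-time leaves 24.7 % of the way to go, and this flask holds D plus X at 24.7 %. At 20.2 turnovers it holds D 0 % and X 0 %. The neighbour flask, charged at [D] = 1.2 M against 0.29 M, reckoned with this half-time counts the same 20.2, and it also ends with D 0 % and X 0 %. Yet its share falls from 57.7 % to 51.8 %, further than here. It ends with G 39.7 % and Z, which counts as two, 21.9 %, against Z 6.98 % here.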